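**Minutes of the meeting on the flask**

common to all: free catalyst 0.39 mM

|  | starting material | second substrate | solid reagent | remark | time |
|---|---|---|---|---|---|
| dawn | 23 mM | 23 mM | 13 mM | run made earlier |  |
| midnight | 23 mM | 23 mM | 19 mM | run made earlier |  |
| dusk | 46 mM | 23 mM | 25.3 mM | run made earlier |  |
| flask | 23 mM | 23.0 mM | 25.3 mM |  | 30 min |

| run | time / min | starting material / % | target / % |
|---|---|---|---|
| dawn | 3.00 | 90.2 | 9.6 |
| dawn | 6.00 | 89.6 | 10.2 |
| dawn | 10.0 | 89.1 | 10.3 |
| dawn | 12.0 | 89.8 | 10.4 |
| dawn | 15.0 | 89.4 | 10.5 |
| dawn | 20.0 | 89.4 | 10.0 |
| midnight | 3.00 | 83.0 | 16.0 |
| midnight | 6.00 | 81.2 | 18.2 |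
| midnight | 10.0 | 81.3 | 18.2 |
| midnight | 12.0 | 81.4 | 18.8 |
| midnight | 15.0 | 81.5 | 18.5 |
| midnight | 20.0 | 80.9 | 17.9 |
| dusk | 4.00 | 80.9 | 18.8 |
| dusk | 8.00 | 78.7 | 21.2 |
| dusk | 10.0 | 78.1 | 21.5 |
| dusk | 15.0 | 78.9 | 21.0 |
| dusk | 20.0 | 78.4 | 21.6 |

(standard deviation of a reading: 0.3 percentage points)

- solid reagent is a solid; its amount is given per volume of the solution
- the numbers in the tables scatter by 0.3 percentage points (one standard deviation)
- at the start none of the solid reagent is in solution

- how much of the starting material has reacted by 30 min
- how much target there is at 30 min, in percent of the starting material charged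

Late in the dawn, midnight and dusk runs the readings stop moving beyond their scatter of 0.3 percentage points, so the meeting treated the flask as a question about its plateau. The forecast came first: 27.4% converted and 27% target, on the ground that “30 min should simply read the plateau”.

I argued for a cheaper road, reckoning with fractions left. Suppose each plateau marks the end of the solid reagent, and each portion of it took one starting material or one second substrate. Then the solid reagent not found as target tells how much second substrate went. The last readings give 0.179 for dawn, 0.204 for midnight and 0.221 for dusk, with mean 0.201. This is the selectivity factor, the logarithm of the fraction of starting material left divided by that of the fraction of second substrate left.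

In the flask the two charges are equal, so on that supposition the two fractions left add to 0.900. That closes with second substrate left at 0.187 and starting material left at 71.3%. I therefore put conversion at 28.7%, more than the forecast's figure, with target just below it.

**Result**

The flask gives 29.3% converted and 28.8% target.

    starting material + free catalyst ⇌ catalyst intermediate A (K = 102 /M, k = 522 /M/s)
    partner + catalyst intermediate A → free catalyst + target (k = 19.7 /M/s)
    second substrate + free catalyst ⇌ catalyst intermediate B (K = 701 /M, k = 83.1 /M/s)
    partner + catalyst intermediate B → free catalyst + second product (k = 52.0 /M/s)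
    solid reagent ⇌ partner, rate k5*(cs5 - [partner]) while solid is left; crystals form when [partner] > cs5 (solubility = 11.0 mM, k = 0.106 /s)

In the flask nearly all of that conversion stands by 4.14 min, far sooner than the 30 min asked, and the solid reagent, the limiting reagent, is at 0% by 3.00 min. Unbound second substrate left in the flask, 18%, is less than unbound starting material left, 71%.

Take the neighbour flask with 9.2 mM of starting material, a charge ratio of 0.400: on the same supposition the fraction of second substrate left plus that ratio times the fraction of starting material left comes to 0.300, and with the carried 0.201 the reckoning puts the starting material left at 58.1%. That neighbour computes to 41.0% converted and 40.0% target.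

All runs are calculated with made-up constants.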